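The runs come from a simulation for substances that don't exist; scatter was added.

**The question.** How far does the share of target among what became target or isomer of the product move when partner goes from 0.300 M to 1.20 M, with substrate at 1.5 M and impurity at 82 mM, after 3.0 d?

| flask | substrate | partner | free catalyst | impurity | remark | time |
|---|---|---|---|---|---|---|
| zeta | 1 M | 0.30 M | 220 mM | 82 mM | run made earlier |  |
| gamma | 1.5 M | 0.30 M | 220 mM | 41 mM | run made earlier |  |
| Friday's | 1.5 M | 0.300 M | 220 mM | 82 mM |  | 3.0 d |
| Monday's | 1.5 M | 0.500 M | 220 mM | 82 mM |  | 3.0 d |
| Sunday's | 1.5 M | 0.800 M | 220 mM | 82 mM |  | 3.0 d |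
| Wednesday's | 1.5 M | 1.20 M | 220 mM | 82 mM |  | 3.0 d |

- zeta (time / h: target / %, isomer of the product / %, substrate / %): 3.00: 8, 2, 92; 6.00: 9, 5, 84; 10.0: 14, 5, 80; 15.0: 18, 4, 78; 25.0: 19, 8, 75; 40.0: 19, 8, 73
- gamma (time / h: target / %, isomer of the product / %, substrate / %): 3.00: 5, 1, 92; 6.00: 9, 4, 86; 10.0: 12, 5, 86; 15.0: 12, 2, 82; 25.0: 13, 5, 84; 40.0: 14, 4, 82

(each reading ± 1.5 percentage points)

- share of target in all that became target or isomer of the product for Friday's, Monday's, Sunday's, Wednesday's, in this order
- how the row runs (falls, then rises / falls all the way / rises all the way / hardly changes / rises, then falls)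

- the numbers in the tables scatter with a standard deviation of 1.5 percentage points
- "hardly changes" means that all values lie within two and a half points (for a concentration: within two and a half percent of the largest)

**Limiting reagent.** At 40.0 h the zeta run held 0.270 M of the two products and the gamma run 0.270 M, against 0.30 M of partner charged. The two runs differed in substrate and in impurity, yet gave about the same amount, so I read partner as the limiting reagent. Even 1.20 M stays below 1.5 M.

**Upper bound.** The gamma run at 15.0 h read a share of 85.7%. But its isomer reading of 2% lies below the 5% before it and the 5% after it, with a scatter of 1.5 percentage points, so I kept to readings from 25.0 h on, where both runs lay flat within that scatter. That tightened the top to the gamma reading at 40.0 h, 77.8%.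

**Lower bound.** The zeta run at 40.0 h gave 70.4%. Friday's flask takes its substrate from the gamma run and its impurity from the zeta run, so I placed it between these readings. My estimate was the plateau share s, the midpoint of the two bounds, 74.1%.

**The forecast.** It gave 72% at each charge, hardly changes, since “their ratio should not depend on partner charge”. That lies inside my bracket but below s. Both numbers extrapolate in partner.

**The flask.**

    free catalyst + impurity → spent catalyst (k = 4.80 M⁻¹ min⁻¹)
    substrate + partner ⇌ target (K = 9.90 M⁻¹, k = 0.00160 M⁻¹ min⁻¹)
    substrate + partner ⇌ isomer of the product (K = 3.00 M⁻¹, k = 6.50 × 10⁻⁴ M⁻¹ min⁻¹)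
    partner → decomposed reagent (k = 7.00 × 10⁻⁵ min⁻¹)
    target + free catalyst ⇌ isomer of the product + free catalyst, rate k5*[free catalyst]*[target] forward; the back reaction follows from the equilibrium constant (k = 0.00450 M⁻¹ min⁻¹)

It gave 76.8% at 0.300 M partner and 76.8% at 1.20 M, hardly changes, inside the bracket and above s. That matches the 76.7% from the two equilibrium constants, thermodynamic control; a run ten times as long leaves Friday's share unchanged. Monday's flask ended with 70.2% of its substrate, and 1 − s of what had turned over gives 7.72% isomer of the product; it held 6.94%. Wednesday's flask, with 34.3% substrate left, gives 17.0%; it held 15.3%.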